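The target is an ent-labdane; in labdane numbering C3 is the carbinol carbon and C4 the gem-dimethyl carbon of ring A. Everything rests on forming C3–C4 while breaking a C4–C7 bond that only the precursor has. The precursor is a pinane from verbenone: C4, C5, C6 and C7 form a cyclobutane, C8 and C17 a spiro-epoxide, and C10 carries a 3-oxopropyl arm. Trivalent titanium opens the epoxide, the C8 radical cleaves the C4–C7 bond, and the C4 radical closes ring A on the aldehyde. One operation gives the C7=C8 alkene, the C17 alcohol and the C3 carbinol. It exploits the 1,4-relation of C4 and C7 across ring B and the C17 oxygen on C8.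

Key step: step 9

Assumption: (1S,5S)-(−)-verbenone 4 is used in high enantiomeric purity; a commercial lot of lower purity would be replaced by material made from enantiopure (−)-α-pinene by allylic oxidation.

Remark on numbering: the pinane intermediates are named as bicyclo[3.1.1]heptanes; their C1, C2, C3, C4, C5, C6 and C7 become C7, C8, C9, C10, C5, C4 and C6 of the target.

Step 1
Reactants: 1 methyl hydrogen (R)-3-methylglutarate
Product: 2 methyl (3R)-5-hydroxy-3-methylpentanoate
Conditions: BH3·SMe2, THF, 0 °C to rt; then H2O
Reagents that add atoms: none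
Why: Chemoselective borane reduction of a carboxylic acid beside an ester (the acid is activated as an acyloxyborane, the methyl ester is not attacked at this temperature), and the stereocentre is not involved.

Step 2
Reactants: 2 methyl (3R)-5-hydroxy-3-methylpentanoate
Product: 3 methyl (3R)-3-methyl-5-oxopentanoate
Conditions: Dess–Martin periodinane, CH2Cl2, 0 °C to rt
Reagents that add atoms: none
Why: Dess–Martin oxidation stops at the aldehyde under near-neutral conditions, and the stereocentre is β to the new carbonyl and cannot epimerise.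

Step 3
Reactants: 4 (1S,5S)-(−)-verbenone; 5 but-3-en-1-ylmagnesium bromide
Product: 7 (1S,4S,5S)-4-(but-3-en-1-yl)-4,6,6-trimethylbicyclo[3.1.1]heptan-2-one, via trimethylsilyl enol ether 6 (not isolated)
Conditions: CuBr·SMe2 (10 mol%), TMSCl, THF, −78 to −30 °C; then 1 M HCl
Reagents that add atoms: but-3-en-1-ylmagnesium bromide 5, C=CCC[Mg]Br
Why: Copper-catalysed, TMSCl-accelerated conjugate addition of a Grignard reagent to the β-methyl enone creates the quaternary carbon (future C10), the butenyl group entering anti to the gem-dimethyl bridge, the only open face of verbenone, so that the methyl group is left syn to that bridge; the acidic work-up hydrolyses 6.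

Step 4
Reactants: 7 (1S,4S,5S)-4-(but-3-en-1-yl)-4,6,6-trimethylbicyclo[3.1.1]heptan-2-one; 3 methyl (3R)-3-methyl-5-oxopentanoate
Product: 11 methyl (3R,5Z)-5-[4-(but-3-en-1-yl)-4,6,6-trimethyl-2-oxobicyclo[3.1.1]heptan-3-ylidene]-3-methylpentanoate, via lithium enolate 8 (not isolated), via lithium aldolate 9 (not isolated), via mesylate 10 (not isolated)
Conditions: LiN(i-Pr)2, THF, −78 °C; then 3, −78 °C; then MsCl, −78 to 0 °C; then DBU, rt
Reagents that add atoms: aldehyde 3, COC(=O)C[C@H](C)CC=O
Why: Directed aldol addition of the only possible enolate of 7 (the other α-carbon is a bridgehead) to aldehyde 3, then mesylation and E1cB elimination in the same flask, should give the conjugated exocyclic enone; the stereocentres of 9 and 10 and the alkene geometry of 11 do not matter because the next step sets C3 of the bicycle anew.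

Step 5
Reactants: 11 methyl (3R,5Z)-5-[4-(but-3-en-1-yl)-4,6,6-trimethyl-2-oxobicyclo[3.1.1]heptan-3-ylidene]-3-methylpentanoate
Product: 13 methyl (3R)-5-[(1S,3S,4R,5R)-4-(but-3-en-1-yl)-4,6,6-trimethyl-2-oxobicyclo[3.1.1]heptan-3-yl]-3-methylpentanoate, via lithium enolate 12 (not isolated)
Conditions: LiBH(s-Bu)3, THF, −78 °C; then t-BuCO2H, −78 °C
Reagents that add atoms: none
Why: Conjugate reduction with LiBH(s-Bu)3, which should add hydride in the 1,4 sense to an s-cis alkylidene ketone whose carbonyl is shielded, gives enolate 12, and kinetic protonation by the hindered acid from the face anti to the gem-dimethyl bridge places the side chain syn to the bridge and cis to the methyl on the neighbouring quaternary carbon, the configuration of the future C9.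

Step 6
Reactants: 13 methyl (3R)-5-[(1S,3S,4R,5R)-4-(but-3-en-1-yl)-4,6,6-trimethyl-2-oxobicyclo[3.1.1]heptan-3-yl]-3-methylpentanoate
Product: 14 methyl (3R)-5-[4-(but-3-en-1-yl)-4,6,6-trimethyl-2-methylidenebicyclo[3.1.1]heptan-3-yl]-3-methylpentanoate
Conditions: Zn, CH2Br2, TiCl4, THF/CH2Cl2, 0 °C to rt
Reagents that add atoms: dibromomethane, BrCBr
Why: Takai–Lombardo methylenation converts hindered, epimerisable ketones under non-basic conditions and tolerates the methyl ester and the terminal alkene, so the α-stereocentre set in step 5 is kept.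

Step 7
Reactants: 14 methyl (3R)-5-[4-(but-3-en-1-yl)-4,6,6-trimethyl-2-methylidenebicyclo[3.1.1]heptan-3-yl]-3-methylpentanoate
Product: 15 methyl (3R)-5-[4'-(but-3-en-1-yl)-4',6',6'-trimethylspiro[oxirane-2,2'-bicyclo[3.1.1]heptan]-3'-yl]-3-methylpentanoate
Conditions: mCPBA (1.0 equiv), NaHCO3, CH2Cl2, 0 °C
Reagents that add atoms: mCPBA, OOC(=O)c1cccc(Cl)c1
Why: Prilezhaev epoxidation is faster at the more electron-rich 1,1-disubstituted exocyclic alkene than at the monosubstituted one and should take place anti to the gem-dimethyl bridge as in β-pinene, giving one spiro-epoxide whose stereocentre is removed again in step 9; NaHCO3 protects the acid-labile epoxide.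

Step 8
Reactants: 15 methyl (3R)-5-[4'-(but-3-en-1-yl)-4',6',6'-trimethylspiro[oxirane-2,2'-bicyclo[3.1.1]heptan]-3'-yl]-3-methylpentanoate
Product: 16 methyl (3R)-5-[4',6',6'-trimethyl-4'-(3-oxopropyl)spiro[oxirane-2,2'-bicyclo[3.1.1]heptan]-3'-yl]-3-methylpentanoate
Conditions: O3, CH2Cl2, −78 °C; then PPh3, −78 °C to rt
Reagents that add atoms: ozone, [O-][O+]=O
Why: Ozonolysis with reductive work-up cleaves the only remaining alkene to the aldehyde under neutral conditions that the spiro-epoxide, the ester and the strained ring should survive.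

Step 9
Reactants: 16 methyl (3R)-5-[4',6',6'-trimethyl-4'-(3-oxopropyl)spiro[oxirane-2,2'-bicyclo[3.1.1]heptan]-3'-yl]-3-methylpentanoate
Product: 18 methyl (3R)-5-[(1S,4aS,6R,8aS)-6-hydroxy-2-(hydroxymethyl)-5,5,8a-trimethyl-1,4,4a,5,6,7,8,8a-octahydronaphthalen-1-yl]-3-methylpentanoate, via ring-opened C4 radical 17 (not isolated)
Conditions: Cp2TiCl2 (2.5 equiv), Mn dust, THF, rt, slow addition of 16; then 1 M HCl
Reagents that add atoms: none
Why: Proposed new method: Cp2TiCl should open the spiro-epoxide homolytically at its more substituted carbon to a tertiary C8 radical carrying the C17–O–Ti group; this cyclobutylcarbinyl radical releases the ring strain by β-scission of the C4–C7 bond, which gives the C7=C8 alkene and the tertiary C4 radical 17, and 17 adds to the aldehyde carbon C3, the alkoxyl radical being reduced by a second Cp2TiCl to the titanium alkoxide so that the otherwise reversible addition is driven forward. The closest known reaction types are the Cp2TiCl-mediated opening of β-pinene oxide with cleavage of the four-membered ring and the Cp2TiCl-mediated cyclisation of epoxide-derived radicals onto aldehydes; their merger in one cascade through a relayed radical is the untested part. Ring A closes in a 6-exo-trig mode at the carbonyl carbon, trans-fused because the C4 radical on C5 and the oxopropyl arm on C10 are trans and both equatorial on the half-chair of ring B. The new C3 stereocentre should arise from a chair transition state with the bulky titanium-bound oxygen equatorial, cis to the C10 methyl, and the reversibility of the C3–C4 bond formation allows an axial alkoxyl radical to return to 17 and be funnelled to the equatorial alkoxide. The step needs regioselective epoxide opening and β-scission (tertiary radicals at C8 and C4, not a primary radical at C6), which the substitution pattern secures, and an aldehyde that Cp2TiCl does not reduce, which holds for aliphatic aldehydes; MnCl2 is a weaker Lewis acid than ZnCl2 and should spare the epoxide.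

Compound list

1 | methyl hydrogen (R)-3-methylglutarate [(3R)-5-methoxy-3-methyl-5-oxopentanoic acid] | COC(=O)C[C@H](C)CC(=O)O | starting material
2 | methyl (3R)-5-hydroxy-3-methylpentanoate | COC(=O)C[C@H](C)CCO | intermediate
3 | methyl (3R)-3-methyl-5-oxopentanoate | COC(=O)C[C@H](C)CC=O | intermediate
4 | (1S,5S)-(−)-verbenone [(1S,5S)-4,6,6-trimethylbicyclo[3.1.1]hept-3-en-2-one] | O=C1C=C(C)[C@@H]2C[C@H]1C2(C)C | starting material
5 | but-3-en-1-ylmagnesium bromide (THF solution) | C=CCC[Mg]Br | starting material
6 | trimethylsilyl enol ether of 7 (C2=C3 enol ether; butenyl anti to the gem-dimethyl bridge) | C1=C(O[Si](C)(C)C)[C@H]2C[C@H](C2(C)C)[C@@]1(C)CCC=C | intermediate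
7 | (1S,4S,5S)-4-(but-3-en-1-yl)-4,6,6-trimethylbicyclo[3.1.1]heptan-2-one (butenyl anti, C4 methyl syn to the gem-dimethyl bridge) | C=CCC[C@@]1(C)CC(=O)[C@H]2C[C@@H]1C2(C)C | intermediate
8 | lithium enolate of 7 (C2=C3) | C1=C([O-])[C@H]2C[C@H](C2(C)C)[C@@]1(C)CCC=C.[Li+] | intermediate
9 | lithium aldolate from 8 and 3 (mixture at C3 of the bicycle and at the carbinol carbon) | COC(=O)C[C@H](C)CC([O-])C1C(=O)[C@H]2C[C@H](C2(C)C)[C@@]1(C)CCC=C.[Li+] | intermediate
10 | β-mesyloxy ketone from 9 (same mixture) | COC(=O)C[C@H](C)CC(OS(C)(=O)=O)C1C(=O)[C@H]2C[C@H](C2(C)C)[C@@]1(C)CCC=C | intermediate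
11 | methyl (3R,5Z)-5-[4-(but-3-en-1-yl)-4,6,6-trimethyl-2-oxobicyclo[3.1.1]heptan-3-ylidene]-3-methylpentanoate (bridgeheads and C4 as in 7; chain cis to the carbonyl expected, geometry lost in step 5) | COC(=O)C[C@H](C)C/C=C1\C(=O)[C@H]2C[C@H](C2(C)C)[C@@]1(C)CCC=C | intermediate
12 | lithium enolate from 1,4-reduction of 11 (C2=C3, fully substituted) | COC(=O)C[C@H](C)CCC1=C([O-])[C@H]2C[C@H](C2(C)C)[C@@]1(C)CCC=C.[Li+] | intermediate
13 | methyl (3R)-5-[(1S,3S,4R,5R)-4-(but-3-en-1-yl)-4,6,6-trimethyl-2-oxobicyclo[3.1.1]heptan-3-yl]-3-methylpentanoate (side chain at C3 syn to the gem-dimethyl bridge and cis to the C4 methyl) | COC(=O)C[C@H](C)CC[C@@H]1C(=O)[C@H]2C[C@H](C2(C)C)[C@@]1(C)CCC=C | intermediate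
14 | methyl (3R)-5-[4-(but-3-en-1-yl)-4,6,6-trimethyl-2-methylidenebicyclo[3.1.1]heptan-3-yl]-3-methylpentanoate (configuration as in 13) | COC(=O)C[C@H](C)CC[C@@H]1C(=C)[C@H]2C[C@H](C2(C)C)[C@@]1(C)CCC=C | intermediate
15 | methyl (3R)-5-[4'-(but-3-en-1-yl)-4',6',6'-trimethylspiro[oxirane-2,2'-bicyclo[3.1.1]heptan]-3'-yl]-3-methylpentanoate (oxirane oxygen anti to the gem-dimethyl bridge; rest as in 13) | COC(=O)C[C@H](C)CC[C@@H]1[C@]3(CO3)[C@H]2C[C@H](C2(C)C)[C@@]1(C)CCC=C | intermediate
16 | methyl (3R)-5-[4',6',6'-trimethyl-4'-(3-oxopropyl)spiro[oxirane-2,2'-bicyclo[3.1.1]heptan]-3'-yl]-3-methylpentanoate (configuration as in 15) | COC(=O)C[C@H](C)CC[C@@H]1[C@]3(CO3)[C@H]2C[C@H](C2(C)C)[C@@]1(C)CCC=O | intermediate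
17 | ring-opened tertiary C4 radical, cyclohexene with C17 bound as Cp2TiCl alkoxide (titanium tetravalent) and free aldehyde | COC(=O)C[C@H](C)CC[C@@H]1C(C[O-])=CC[C@H]([C](C)C)[C@@]1(C)CCC=O.[Ti+4].[Cl-].c1cc[cH-]c1.c1cc[cH-]c1 | intermediate
18 | methyl (3R)-5-[(1S,4aS,6R,8aS)-6-hydroxy-2-(hydroxymethyl)-5,5,8a-trimethyl-1,4,4a,5,6,7,8,8a-octahydronaphthalen-1-yl]-3-methylpentanoate (CNP0313905.1) | COC(=O)C[C@H](C)CC[C@@H]1C(CO)=CC[C@@H]2C(C)(C)[C@H](O)CC[C@@]12C | target

Total step count: 9. Longest linear sequence: 8 steps (steps 1, 2 and 4 to 9, from monoester 1); the branch from verbenone 4 runs over 7 steps (steps 3 to 9) and joins the main line in step 4.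

Steps most likely to fail

Step 9 (the labelled step). The ring-opened tertiary radical may be captured or reduced by trivalent titanium before it adds to the aldehyde, so that the epoxide opens and the cyclobutane breaks but ring A does not close. The fallback separates the two events with known chemistry and sets out from 16. Cp2TiCl in excess, added in one portion, should convert 16 into isopropenyl aldehyde F1; this is the known course of such openings of β-pinene oxide, in which the tertiary radical is captured by titanium and loses a β-hydrogen. F1 is then closed by the known HAT-initiated alkene–carbonyl radical cyclisation (Fe(acac)3, PhSiH3, EtOH, 60 °C): the same tertiary C4 radical is regenerated from the isopropenyl group and adds to the aldehyde. This comes back to the route at 18.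

Step 5. Hydride may attack the carbonyl carbon instead of the β-carbon, or the enolate may be protonated from the bridge face, which would give the wrong configuration at the future C9. The fallback sets out from 11 and separates reduction from protonation. Copper hydride 1,4-hydrosilylation ([(Ph3P)CuH]6 catalytic, PhMe2SiH, toluene, rt) should give the isolable silyl enol ether F2. F2 is then protodesilylated at low temperature (TBAF, AcOH, THF, −78 °C), so that the proton is delivered in a separate, controllable step from the open face. This comes back at 13.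

Step 4. The hindered aldolate may revert by retro-aldol cleavage or close onto the methyl ester as a lactone on warming, or mesylation and elimination may stay incomplete in the one-flask sequence. The fallback sets out from silyl enol ether 6, isolated by a non-aqueous work-up of step 3. Mukaiyama aldol addition of 6 to aldehyde 3 (BF3·OEt2, CH2Cl2, −78 °C) should give β-hydroxy ketone F3, which is purified and dehydrated in a separate operation (MsCl, Et3N, CH2Cl2; then DBU). This comes back at 11.

Further compounds

F1 | step 9 | methyl (3R)-5-[2-(hydroxymethyl)-6-methyl-6-(3-oxopropyl)-5-(prop-1-en-2-yl)cyclohex-2-en-1-yl]-3-methylpentanoate (side chain, ring methyl and isopropenyl all cis) | COC(=O)C[C@H](C)CC[C@@H]1C(CO)=CC[C@H](C(C)=C)[C@@]1(C)CCC=O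
F2 | step 5 | dimethylphenylsilyl enol ether of 13 (C2=C3) | COC(=O)C[C@H](C)CCC1=C(O[Si](C)(C)c3ccccc3)[C@H]2C[C@H](C2(C)C)[C@@]1(C)CCC=C
F3 | step 4 | β-hydroxy ketone, aldol adduct of 7 and 3 (mixture at the two new centres) | COC(=O)C[C@H](C)CC(O)C1C(=O)[C@H]2C[C@H](C2(C)C)[C@@]1(C)CCC=C
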